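**Retrosynthetic overview**

- The ylidene butenolide is cut at its exocyclic C=C bond: vinylogous aldol condensation of 4-methylfuran-2(5H)-one (ring bought intact) with a C15 enal.
- The 13E alkene with its C16 hydroxymethyl group comes from stereoretentive hydroxymethylation of an E enol triflate of a β-keto ester, made by C-acylation of the C13 methyl ketone.
- That ketone, 14,15-dinorlabd-8-en-13-one, is the acid-opened form of sclareol oxide, with the alkene moved to C8=C9.
- The strategy rests on the trans-fused decalin, rings A and B (C1–C10; gem-dimethyl C4, C5–H, C10–CH3), with the chain C11–C13 on C9: a head-to-tail folded farnesyl unit whose C8 lies six atoms from the C13 oxygen.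
- Ring order: rings A and B and a temporary pyran (C8–O–C13) close together in the cyclase-mediated bicyclisation of farnesylacetone (step 1); the pyran is opened in step 2.

Key step: step 1

Remark: labdane numbering is used for the terpenoid part (ring A = C1–C5/C10, ring B = C5–C10, chain C11–C16 on C9); R is the (4aS,8aS)-2,5,5,8a-tetramethyl-3,4,4a,5,6,7,8,8a-octahydronaphthalen-1-yl group; geometrically pure commercial (5E,9E)-farnesylacetone is assumed, and the recombinant whole cells are treated as a catalyst preparation, not as a synthetic step.

**Route**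

Step 1
Reactants: 1 (5E,9E)-farnesylacetone
Product: 2 sclareol oxide (8α,13-epoxy-14,15-dinorlabd-12-ene; 5S,8R,9R,10S)
Conditions: E. coli whole cells overexpressing the squalene–hopene cyclase of Alicyclobacillus acidocaldarius, citrate buffer pH 6.0, 0.1% sodium dodecyl sulfate, 37 °C, 48–72 h; extraction
Reagents that add atoms: none
Why: The catalytic aspartic acid of the cyclase protonates C3 of the terminal C3=C4 alkene, the C4 cation is attacked by C5 of the C5=C10 alkene and the resulting C10 cation by C9 of the C8=C9 alkene, after which the C13 carbonyl oxygen adds to the C8 cation and the oxocarbenium ion loses a proton from C12 to leave the enol ether. The closest known reaction type is the squalene–hopene cyclase polycyclisation of truncated polyprenoids with an oxygen terminator (homofarnesol to ambroxide, farnesyl ketones to cyclic enol ethers), so both the enzyme class and the mode of termination are precedented. Ring A closes 6-endo-trig (C4–C5), ring B closes 6-endo-trig (C9–C10), and the pyran closes as a six-membered capture of the tertiary C8 cation by oxygen with the C=O unit inside the new ring. C5 and C10 follow from antiperiplanar addition across the E C5=C10 alkene in a chair fold (trans ring fusion), C9 from the same anti addition across the E C8=C9 alkene in the second chair (C9–H anti to C10–CH3, chain equatorial), and C8 from equatorial attack of the tethered oxygen anti to the new C9–C10 bond (8α-O, 8β-CH3); the absolute sense is imposed by the active site, which holds one pre-folded chair–chair conformer and protonates a single alkene face. The step needs complete bicyclisation and oxygen termination instead of early proton loss or water capture; the all-E geometry of 1, the ketone placed six atoms from C8 and the water-poor pocket should secure this.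

Step 2
Reactants: 2 sclareol oxide
Product: 4 olefinic methyl ketone 14,15-dinorlabd-8-en-13-one (4-R-butan-2-one), via hydroxy ketone 3 (not isolated)
Conditions: 57% aq. HI (0.3 equiv), benzene, 80 °C
Reagents that add atoms: water, O (its oxygen ends as the ketone oxygen when the path through 3 is followed; the former ring oxygen leaves as water)
Why: Acid-mediated enol ether hydrolysis followed by E1 dehydration and alkene isomerisation: protonation at C12 and hydration open the pyran to 3, ionisation of the tertiary C8–O bond and proton loss give the olefinic ketones, and reversible protonation should funnel them to the tetrasubstituted C8=C9 isomer, which alone is free of the 1,3-diaxial C8–CH3/C10–CH3 interaction of the ring-closed forms, while C5 and C10 are not touched.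

Step 3
Reactants: 4 14,15-dinorlabd-8-en-13-one
Product: 5 β-keto ester ethyl 3-oxo-5-R-pentanoate
Conditions: NaH (2.5 equiv), (EtO)2CO, THF, reflux; then AcOH
Reagents that add atoms: diethyl carbonate, CCOC(=O)OCC
Why: Claisen-type C-acylation of a methyl ketone with a dialkyl carbonate, in which the less hindered methyl terminus (C16 side is not involved; the new carbon is C14/C15 of the later chain) is acylated under equilibrating conditions and the product is drained from the equilibrium as its stabilised sodium enolate, the C8=C9 alkene being inert to NaH.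

Step 4
Reactants: 5 ethyl 3-oxo-5-R-pentanoate
Product: 6 enol triflate ethyl (2E)-5-R-3-{[(trifluoromethyl)sulfonyl]oxy}pent-2-enoate
Conditions: Tf2O, 25% aq. Me4NOH, hexanes, 5 °C
Reagents that add atoms: trifluoromethanesulfonic anhydride, O=S(=O)(OS(=O)(=O)C(F)(F)F)C(F)(F)F
Why: Stereoselective O-sulfonylation of a β-keto ester enolate under biphasic Schotten–Baumann-type conditions, where the non-chelating tetramethylammonium counter-ion lets the enolate react from its open, dipole-minimised form so that the triflate is expected trans to the ester (E), which places the C11–C12 chain cis to the ester carbon as the target requires.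

Step 5
Reactants: 6 E enol triflate
Product: 7 hydroxy enoate ethyl (2E)-3-(hydroxymethyl)-5-R-pent-2-enoate
Conditions: Bu3SnCH2OH, Pd(PPh3)4 (5 mol %), LiCl, 1,4-dioxane, 90 °C
Reagents that add atoms: (tributylstannyl)methanol, CCCC[Sn](CCCC)(CCCC)CO
Why: Stille hydroxymethylation, in which the electron-poor vinyl triflate adds oxidatively to zerovalent palladium, LiCl assists transmetalation of the hydroxymethyl group from tin, and reductive elimination proceeds with retention of alkene geometry, the trans hydroxy ester being unable to lactonise.

Step 6
Reactants: 7 hydroxy enoate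
Product: 8 silyl ether ethyl (2E)-3-{[(tert-butyldimethylsilyl)oxy]methyl}-5-R-pent-2-enoate
Conditions: TBSCl, imidazole, DMF, rt
Reagents that add atoms: tert-butyldimethylsilyl chloride, CC(C)(C)[Si](C)(C)Cl
Why: Standard imidazole-promoted silylation of a primary allylic alcohol, needed so that only the ester-derived carbinol is oxidised in step 8.

Step 7
Reactants: 8 silyl-protected enoate
Product: 9 allylic alcohol (2E)-3-{[(tert-butyldimethylsilyl)oxy]methyl}-5-R-pent-2-en-1-ol
Conditions: i-Bu2AlH (2.2 equiv), CH2Cl2, −78 °C; aq. KNaC4H4O6
Reagents that add atoms: none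
Why: 1,2-Reduction of an α,β-unsaturated ester by diisobutylaluminium hydride, which leaves the silyl ether, both alkenes and the alkene geometry untouched.

Step 8
Reactants: 9 allylic alcohol
Product: 10 enal (2E)-3-{[(tert-butyldimethylsilyl)oxy]methyl}-5-R-pent-2-enal
Conditions: MnO2 (excess), CH2Cl2, rt
Reagents that add atoms: none
Why: Heterogeneous MnO2 oxidation is selective for allylic alcohols, stops at the aldehyde and is neutral, so the E geometry of the β,β-disubstituted enal should be kept if the product is used without delay.

Step 9
Reactants: 10 enal; 11 4-methylfuran-2(5H)-one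
Product: 14 silyl ether of the target (5Z)-5-[(2E)-3-(silyloxymethyl)-5-R-pent-2-en-1-ylidene]-4-methylfuran-2(5H)-one, via silyloxyfuran 12 (not isolated), via silylated aldol adduct 13 (not isolated)
Conditions: 11, i-Pr2NEt, TBSOTf, CH2Cl2, 0 °C; 10, −78 → 0 °C; then DBU, 0 °C → rt
Reagents that add atoms: none
Why: Vinylogous Mukaiyama aldol addition followed by E1cB elimination in one pot: TBSOTf and the amine convert 11 into the aromatic 2-silyloxyfuran 12, which attacks the silyl-activated enal 1,2 through C5 to give 13, and DBU then removes the acidic C5–H and expels silanolate to form the exocyclic alkene, whose Z geometry (chain on the side of the ring oxygen) is enforced by the C4 methyl group.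

Step 10
Reactants: 14 silyl ether of the target
Product: 15 target (5Z)-5-[(2E)-3-(hydroxymethyl)-5-R-pent-2-en-1-ylidene]-4-methylfuran-2(5H)-one
Conditions: HF·pyridine, pyridine, THF, 0 °C → rt
Reagents that add atoms: none
Why: Fluoride-mediated cleavage of a primary silyl ether under buffered conditions that should spare the base-sensitive ylidene lactone, the triene geometry and the C8=C9 alkene.

**Compound list**

1 | (5E,9E)-farnesylacetone, (5E,9E)-6,10,14-trimethylpentadeca-5,9,13-trien-2-one | CC(C)=CCC/C(C)=C/CC/C(C)=C/CCC(C)=O | starting material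
2 | sclareol oxide, (4aR,6aS,10aS,10bR)-3,4a,7,7,10a-pentamethyl-4a,5,6,6a,7,8,9,10,10a,10b-decahydro-1H-benzo[f]chromene | CC1=CC[C@H]2[C@](C)(O1)CC[C@H]3C(C)(C)CCC[C@]23C | intermediate
3 | 8α-hydroxy-14,15-dinorlabdan-13-one, 4-[(1R,2R,4aS,8aS)-2-hydroxy-2,5,5,8a-tetramethyldecahydronaphthalen-1-yl]butan-2-one (not isolated) | CC(=O)CC[C@H]1[C@](C)(O)CC[C@H]2C(C)(C)CCC[C@]12C | intermediate
4 | 14,15-dinorlabd-8-en-13-one, 4-[(4aS,8aS)-2,5,5,8a-tetramethyl-3,4,4a,5,6,7,8,8a-octahydronaphthalen-1-yl]butan-2-one | CC(=O)CCC1=C(C)CC[C@H]2C(C)(C)CCC[C@]12C | intermediate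
5 | ethyl 3-oxo-5-R-pentanoate | CCOC(=O)CC(=O)CCC1=C(C)CC[C@H]2C(C)(C)CCC[C@]12C | intermediate
6 | ethyl (2E)-5-R-3-{[(trifluoromethyl)sulfonyl]oxy}pent-2-enoate | CCOC(=O)/C=C(/OS(=O)(=O)C(F)(F)F)CCC1=C(C)CC[C@H]2C(C)(C)CCC[C@]12C | intermediate
7 | ethyl (2E)-3-(hydroxymethyl)-5-R-pent-2-enoate | CCOC(=O)/C=C(/CO)CCC1=C(C)CC[C@H]2C(C)(C)CCC[C@]12C | intermediate
8 | ethyl (2E)-3-{[(tert-butyldimethylsilyl)oxy]methyl}-5-R-pent-2-enoate | CCOC(=O)/C=C(/CO[Si](C)(C)C(C)(C)C)CCC1=C(C)CC[C@H]2C(C)(C)CCC[C@]12C | intermediate
9 | (2E)-3-{[(tert-butyldimethylsilyl)oxy]methyl}-5-R-pent-2-en-1-ol | OC/C=C(/CO[Si](C)(C)C(C)(C)C)CCC1=C(C)CC[C@H]2C(C)(C)CCC[C@]12C | intermediate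
10 | (2E)-3-{[(tert-butyldimethylsilyl)oxy]methyl}-5-R-pent-2-enal | O=C/C=C(/CO[Si](C)(C)C(C)(C)C)CCC1=C(C)CC[C@H]2C(C)(C)CCC[C@]12C | intermediate
11 | 4-methylfuran-2(5H)-one | CC1=CC(=O)OC1 | starting material
12 | tert-butyldimethyl[(4-methylfuran-2-yl)oxy]silane (not isolated) | Cc1coc(O[Si](C)(C)C(C)(C)C)c1 | intermediate
13 | 5-[(2E)-1-[(tert-butyldimethylsilyl)oxy]-3-{[(tert-butyldimethylsilyl)oxy]methyl}-5-R-pent-2-en-1-yl]-4-methylfuran-2(5H)-one, diastereomer mixture at the two new sp3 centres (not isolated) | CC1=CC(=O)OC1C(O[Si](C)(C)C(C)(C)C)/C=C(/CO[Si](C)(C)C(C)(C)C)CCC1=C(C)CC[C@H]2C(C)(C)CCC[C@]12C | intermediate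
14 | (5Z)-5-[(2E)-3-{[(tert-butyldimethylsilyl)oxy]methyl}-5-R-pent-2-en-1-ylidene]-4-methylfuran-2(5H)-one | CC1=CC(=O)O/C1=C\C=C(\CO[Si](C)(C)C(C)(C)C)CCC1=C(C)CC[C@H]2C(C)(C)CCC[C@]12C | intermediate
15 | (5Z)-5-{(2E)-3-(hydroxymethyl)-5-[(4aS,8aS)-2,5,5,8a-tetramethyl-3,4,4a,5,6,7,8,8a-octahydronaphthalen-1-yl]pent-2-en-1-ylidene}-4-methylfuran-2(5H)-one | CC1=CC(=O)O/C1=C\C=C(\CO)CCC1=C(C)CC[C@H]2C(C)(C)CCC[C@]12C | target

**Step count and risks**

Total step count: 10. Longest linear sequence: 10 steps (1 to 15; 11 is bought).

Steps most likely to fail: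

Step 1. The bicyclisation may stall because the water-insoluble ketone reaches the membrane-bound enzyme too slowly, or the cation may be lost by proton elimination after one ring instead of being carried through to oxygen capture. The fallback sets out from 1 and comes back at 2. Chemical proton-initiated bicyclisation of 1 with FSO3H in 2-nitropropane at −78 °C, a known superacid cyclisation of farnesyl ketones to the racemic tricyclic enol ether, would give 2 together with its mirror image, ent-sclareol oxide F1. Preparative chromatography on a chiral stationary phase (cellulose tris(3,5-dimethylphenylcarbamate), supercritical CO2/2-propanol) would then deliver 2 as a single enantiomer. Its sense would be assigned by optical rotation against material of the natural series.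

Step 2. Re-closure of the C8 cation onto the carbonyl oxygen (or onto the enol carbon) may compete with proton loss, and the double bond may migrate incompletely, so that the mixture stops short of the C8=C9 ketone. The fallback sets out from 2 and comes back at 4. Hydrolysis with dilute aqueous oxalic acid in THF at room temperature would be stopped at the hydroxy ketone 3, which is isolated. Acetylation of its tertiary hydroxyl with AcCl and N,N-dimethylaniline would give 8α-acetoxy-14,15-dinorlabdan-13-one F2. Elimination of acetic acid in refluxing 2,4,6-collidine, a base-mediated process with no free cation, would give the olefinic ketones, chiefly 14,15-dinorlabd-8(17)-en-13-one F3 and its C7=C8 isomer. Catalytic I2 in benzene at 80 °C under anhydrous conditions would then move the double bond to C8=C9, giving 4.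

Step 5. Transmetalation of the sp3 hydroxymethyl group from tin may be slow, so that butyl transfer, reduction of the triflate or erosion of the alkene geometry at the vinylpalladium stage compete. The fallback sets out from 6 and comes back at 7. The one-carbon unit would be introduced as carbon monoxide: reductive carbonylation of 6 (Pd(PPh3)4, CO at 1 atm, slow addition of Bu3SnH, THF, 50 °C) should give ethyl (2E)-3-formyl-5-R-pent-2-enoate F4 with retention of geometry. Luche reduction (NaBH4, CeCl3·7H2O, MeOH, −40 °C) would then reduce the aldehyde chemoselectively in the presence of the ester to give 7.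

**Further compounds**

F1 | step 1 | ent-sclareol oxide, (4aS,6aR,10aR,10bS)-3,4a,7,7,10a-pentamethyl-4a,5,6,6a,7,8,9,10,10a,10b-decahydro-1H-benzo[f]chromene | CC1=CC[C@@H]2[C@@](C)(O1)CC[C@@H]3C(C)(C)CCC[C@@]23C
F2 | step 2 | 8α-acetoxy-14,15-dinorlabdan-13-one | CC(=O)CC[C@H]1[C@](C)(OC(C)=O)CC[C@H]2C(C)(C)CCC[C@]12C
F3 | step 2 | 14,15-dinorlabd-8(17)-en-13-one | CC(=O)CC[C@H]1C(=C)CC[C@H]2C(C)(C)CCC[C@]12C
F4 | step 5 | ethyl (2E)-3-formyl-5-R-pent-2-enoate | CCOC(=O)/C=C(/C=O)CCC1=C(C)CC[C@H]2C(C)(C)CCC[C@]12C
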